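**Plan**
- Retrosynthesis: the C4 acetate and the C3 chlorohydrin ester come off first; the C11 carbinol goes back to a methyl ester; ring B is then cut at C6=C7 and C9–C10. This leaves a ring-A enal (C6 as CHO on C5, C5=C10 tetrasubstituted) and methyl acetoacetate (CH3 = C9, C=O = C8, CH2 = C7, ester carbon = C11).
- Enabling feature: the dienol form of ring B (C5=C6–C7=C8–O with sp3 C9 and C10) is the 6π ring-closure product of the triene C10=C5–C6=C7–C8(O)=C9. Its C6=C7 bond joins an aldehyde carbon to a methylene lying between the C8 carbonyl and C11.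
- Forward order: ring A is built first from 2-methylcyclohex-2-en-1-one (trans C3/C4 diol locked as acetonide, C10 methyl, C6 formyl). Ring B is closed onto it in one flask, then C11 is completed, the C5 hydrogen is put in, and O3 and O4 are acylated.
- Stereochemistry: C4 from a CBS reduction relayed by hydroxyl-directed epoxidation; C3 by inversion in the epoxide hydrolysis; C10 from ring A through acetonide-biased torquoselectivity; C5 by axial protonation of the ring-B dienolate; C2'/C3' from an asymmetric epoxidation and an inverting chloride opening.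

Key step: step 9

Remark: eudesmane numbering is used (ring A = C1–C5 and C10; ring B = C5–C10; C11 on C7). In the given structure O3 and O4 are trans, both equatorial on the 5R,10R trans-decalin, and the acyl group is (2R,3S).

Step 1
Reactants: 1 2-methylcyclohex-2-en-1-one
Product: 2 (S)-2-methylcyclohex-2-en-1-ol
Conditions: (R)-2-methyl-CBS-oxazaborolidine (10 mol %), catecholborane, PhMe, −78 °C
Reagents that add atoms: none
Why: Corey–Bakshi–Shibata reduction, in which the oxazaborolidine–borane complex binds the ketone with the larger α-methylalkenyl arm away from the catalyst and delivers hydride to one carbonyl face, should set the (S)-carbinol that later relays its configuration to C4.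

Step 2
Reactants: 2 (S)-2-methylcyclohex-2-en-1-ol
Product: 3 (1S,2S,3R)-2,3-epoxy-2-methylcyclohexan-1-ol (epoxide cis to OH)
Conditions: mCPBA, CH2Cl2, 0 °C
Reagents that add atoms: mCPBA, OOC(=O)c1cccc(Cl)c1
Why: hydroxyl-directed (Henbest) epoxidation, in which hydrogen bonding of the allylic OH to the peracid should deliver oxygen to the alkene face syn to the hydroxyl, fixes the future C4 and C3 centres from the carbinol.

Step 3
Reactants: 3 (1S,2S,3R)-2,3-epoxy-2-methylcyclohexan-1-ol
Product: 4 (2R,3R)-2,3-epoxy-2-methylcyclohexan-1-one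
Conditions: Dess–Martin periodinane, CH2Cl2, 23 °C
Reagents that add atoms: none
Why: Dess–Martin oxidation of the secondary alcohol under neutral conditions should give the epoxy ketone without touching the two epoxide stereocentres.

Step 4
Reactants: 4 (2R,3R)-2,3-epoxy-2-methylcyclohexan-1-one
Product: 5 (2R,3S)-2,3-dihydroxy-2-methylcyclohexan-1-one (trans diol)
Conditions: HClO4 (cat.), THF/H2O, 50 °C
Reagents that add atoms: water, O
Why: acid-catalysed epoxide hydrolysis in which water attacks the epoxide carbon remote from the carbonyl group with inversion (the quaternary α-carbon is deactivated by the adjacent C=O and also blocks β-elimination) should keep the tertiary centre and give the trans diol.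

Step 5
Reactants: 5 (2R,3S)-2,3-dihydroxy-2-methylcyclohexan-1-one
Product: 6 (3aR,7aS)-2,2,3a-trimethylhexahydro-1,3-benzodioxol-4-one (trans-fused acetonide of 5)
Conditions: 2-methoxypropene, PPTS (cat.), CH2Cl2, 0 → 23 °C
Reagents that add atoms: 2-methoxypropene, COC(C)=C
Why: acid-catalysed ketalisation with an enol ether should close the trans-fused dioxolane, which protects both oxygens and pins them equatorial with the C4 methyl group axial, the conformational lock used in step 9.

Step 6
Reactants: 6 (3aR,7aS)-2,2,3a-trimethylhexahydro-1,3-benzodioxol-4-one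
Product: 7 (3aR,7aS)-2,2,3a,5-tetramethylhexahydro-1,3-benzodioxol-4-one (C5 epimers)
Conditions: LiN(iPr)2, MeI, THF, −78 → 0 °C
Reagents that add atoms: iodomethane, CI
Why: alkylation of the lithium enolate, which can form only on the CH2 side because the other α-carbon is quaternary, should give the methyl ketone as an epimer mixture that is of no consequence because this carbon (C10) becomes sp2 in step 7.

Step 7
Reactants: 7 (3aR,7aS)-2,2,3a,5-tetramethylhexahydro-1,3-benzodioxol-4-one
Product: 8 (3aR,7aS)-2,2,3a,5-tetramethyl-3a,6,7,7a-tetrahydro-1,3-benzodioxol-4-yl trifluoromethanesulfonate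
Conditions: KN(SiMe3)2, PhNTf2, THF, −78 → 0 °C
Reagents that add atoms: N-phenylbis(trifluoromethanesulfonimide), O=S(=O)(N(c1ccccc1)S(=O)(=O)C(F)(F)F)C(F)(F)F
Why: enol triflate formation, in which the only remaining α-hydrogen sits on the methyl-bearing carbon, so that O-sulfonylation of the potassium enolate can give only the tetrasubstituted C5=C10 enol triflate.

Step 8
Reactants: 8 enol triflate
Product: 9 (3aS,7aS)-2,2,3a,5-tetramethyl-3a,6,7,7a-tetrahydro-1,3-benzodioxole-4-carbaldehyde (ring-A enal; CHO carbon = C6)
Conditions: Pd(PPh3)4 (cat.), LiCl, CO (1 atm), Bu3SnH (slow addition), THF, 50 °C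
Reagents that add atoms: carbon monoxide, [C-]#[O+]
Why: palladium-catalysed reductive carbonylation (formylation) of a vinyl triflate, by oxidative addition to zerovalent palladium, CO insertion and hydride transfer from tin to the acylpalladium species, should give the tetrasubstituted enal without touching the stereocentres.

Step 9
Reactants: 9 ring-A enal; 10 methyl acetoacetate
Product: 14 methyl (3S,4S,10R)-8-(tert-butyldimethylsilyloxy)-3,4-(isopropylidenedioxy)-12,13-dinoreudesma-5,7-dien-11-oate (ring B closed; CO2Me on C7; OTBS on C8), via dienone 11 (not isolated), via 2H-pyran 12 (not isolated), via silyloxytriene 13 (not isolated)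
Conditions: piperidine (10 mol %), AcOH (10 mol %), 4 Å MS, PhMe, 80 °C; then Et3N, TBSOTf, 0 °C; then 60 °C
Reagents that add atoms: tert-butyldimethylsilyl trifluoromethanesulfonate, CC(C)(C)[Si](C)(C)OS(=O)(=O)C(F)(F)F
Why: Knoevenagel condensation of the aldehyde carbon C6 with the active methylene of 10 (the future C7) gives the (E)-alkylidene acetoacetate 11, which rests as its oxa-6π valence isomer 12; ring-opening of 12 returns 11 with the acetyl group cis to C5, soft enolisation of that methyl ketone (its CH3, the future C9, is the only enolisable position) gives silyloxytriene 13, and thermal disrotatory 6π-electrocyclisation of C10=C5–C6=C7–C8(OSi)=C9 forms the C9–C10 bond. The closest known reaction type is the domino condensation/6π-electrocyclisation (formal [3+3] annulation) of enals with 1,3-dicarbonyl compounds, together with the isophorone-type closure of a dienyl methyl ketone enol derivative onto a fully substituted terminus. Ring B closes as a six-membered ring by a pericyclic 6π closure, so no ionic attack on the tetrasubstituted C10 is needed, the C6=C7 bond having been made by the condensation in the same flask. C10 is the only new stereocentre (C5 is still sp2) and is set by torquoselectivity under control of ring A: the trans-fused acetonide holds O3 and O4 equatorial and the C4 methyl axial, so only the rotation that brings C9 onto the face of O4 and turns the C10 methyl axial, syn to the C4 methyl, lets ring A pass through a chair. The step needs carbon rather than oxygen closure and condensation at C7 rather than C9: the first is secured because the oxa-closure to 12 is reversible whereas the silyl enol ether closes irreversibly, the second because C7 is the doubly activated methylene of 10, whose ester carbon is kept as the future C11.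

Step 10
Reactants: 14 ring-B silyl dienol ether ester
Product: 16 (3S,4S,10R)-8,11-bis(tert-butyldimethylsilyloxy)-3,4-(isopropylidenedioxy)eudesma-5,7-diene, via lithium alkoxide 15 (not isolated)
Conditions: MeLi, CeCl3, THF, −78 → −20 °C; then TBSOTf, −78 → 0 °C
Reagents that add atoms: methyllithium, [Li]C; tert-butyldimethylsilyl trifluoromethanesulfonate, CC(C)(C)[Si](C)(C)OS(=O)(=O)C(F)(F)F
Why: double addition of the weakly basic organocerium reagent to the methyl ester (the C8 ketone is masked as its silyl dienol ether) builds the C11 dimethylcarbinol, and the alkoxide is capped in the same flask, the added silyl triflate giving the same bis-silyl product even if a 1,5 oxygen-to-oxygen silyl shift from O8 has occurred.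

Step 11
Reactants: 16 bis-silyl diene
Product: 17 (3S,4S,5R,10R)-11-(tert-butyldimethylsilyloxy)-3,4-(isopropylidenedioxy)eudesm-6-en-8-one
Conditions: Bu4NF, AcOH, THF, 0 → 23 °C
Reagents that add atoms: none
Why: fluoride desilylation of the silyl dienol ether (the hindered tertiary alkyl silyl ether is inert) gives the ring-B dienolate, which is protonated under acetate buffering and equilibrated to the conjugated 6-en-8-one, the proton at C5 being delivered axially on the face anti to the axial methyl groups on C4 and C10, which sets 5R and the trans ring fusion.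

Step 12
Reactants: 17 enone acetonide
Product: 18 (3S,4S,5R,10R)-11-(tert-butyldimethylsilyloxy)-3,4-dihydroxyeudesm-6-en-8-one
Conditions: AcOH/THF/H2O (3:1:1), 40 °C
Reagents that add atoms: none
Why: acid-catalysed acetal hydrolysis of the strained trans-fused dioxolane should proceed under conditions mild enough to leave the tertiary silyl ether and the β-silyloxy enone intact.

Step 13
Reactants: 19 (E)-2-methylbut-2-en-1-ol
Product: 20 [(2R,3R)-2,3-dimethyloxiran-2-yl]methanol
Conditions: Ti(OiPr)4 (cat.), D-(−)-diisopropyl tartrate (cat.), t-BuOOH, 4 Å MS, CH2Cl2, −20 °C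
Reagents that add atoms: tert-butyl hydroperoxide, CC(C)(C)OO
Why: Sharpless asymmetric epoxidation, in which the titanium tartrate complex delivers oxygen to one face of the trisubstituted (E)-allylic alcohol, should set both centres as (2R,3R) with the D-(−)-tartrate ester (the L-(+)-ester gives the (2S,3S) series with (E)-2-alken-1-ols).

Step 14
Reactants: 20 [(2R,3R)-2,3-dimethyloxiran-2-yl]methanol
Product: 21 (2S,3R)-2,3-dimethyloxirane-2-carboxylic acid
Conditions: RuCl3 (cat.), NaIO4, MeCN/EtOAc/H2O, 0 → 23 °C
Reagents that add atoms: water, O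
Why: ruthenium tetroxide-catalysed oxidation of the primary alcohol to the acid (through the aldehyde hydrate) leaves the epoxide untouched, the change of the C2 descriptor being only a change of substituent priority.

Step 15
Reactants: 21 (2S,3R)-2,3-dimethyloxirane-2-carboxylic acid
Product: 22 (2R,3S)-3-chloro-2-hydroxy-2-methylbutanoic acid
Conditions: HCl (4 M in dioxane), Et2O, 0 °C
Reagents that add atoms: hydrogen chloride, Cl
Why: acid-promoted ring-opening of the glycidic acid by chloride at C3, the carbon remote from the carboxyl group (the quaternary C2 next to the carboxyl is deactivated toward substitution), follows an SN2 course with inversion and converts (2S,3R) into (2R,3S).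

Step 16
Reactants: 22 (2R,3S)-3-chloro-2-hydroxy-2-methylbutanoic acid
Product: 24 (2R,3S)-3-chloro-2-methyl-2-(triethylsilyloxy)butanoic acid, via bis-silyl derivative 23 (not isolated)
Conditions: TESOTf, 2,6-lutidine, CH2Cl2, −78 → 0 °C; then H2O, THF, 0 °C
Reagents that add atoms: triethylsilyl trifluoromethanesulfonate, CC[Si](CC)(CC)OS(=O)(=O)C(F)(F)F
Why: silylation with a silyl triflate covers the hindered tertiary hydroxyl and the carboxyl group, and the labile silyl ester alone is hydrolysed in the aqueous stage, so the acid can be activated without epoxide re-closure or self-acylation.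

Step 17
Reactants: 18 diol enone; 24 silyl-protected acid
Product: 26 (3S,4S,5R,10R)-11-(tert-butyldimethylsilyloxy)-4-hydroxy-3-[(2R,3S)-3-chloro-2-methyl-2-(triethylsilyloxy)butanoyloxy]eudesm-6-en-8-one, via mixed anhydride 25 (not isolated)
Conditions: 2,4,6-trichlorobenzoyl chloride, Et3N, THF, 23 °C; then 18, DMAP, PhMe, 40 °C
Reagents that add atoms: none
Why: Yamaguchi esterification through the mixed anhydride and the acylpyridinium ion should acylate the secondary equatorial C3 hydroxyl in preference to the tertiary C4 hydroxyl, and the acid has no α-hydrogen to epimerise or eliminate.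

Step 18
Reactants: 26 C3 ester
Product: 28 target (3S,4S,5R,10R)-4-acetoxy-3-[(2R,3S)-3-chloro-2-hydroxy-2-methylbutanoyloxy]-11-hydroxyeudesm-6-en-8-one, via silylated acetate 27 (not isolated)
Conditions: Ac2O, DMAP, Et3N, CH2Cl2, 40 °C; then HF·pyridine, THF, 0 → 23 °C
Reagents that add atoms: acetic anhydride, CC(=O)OC(C)=O
Why: DMAP-catalysed acyl transfer acetylates the only free hydroxyl (tertiary O4) under conditions too weakly basic to enolise the enone toward C5, and fluoride then removes both tertiary silyl ethers without affecting the esters or the chlorohydrin.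

**Compound list**
1 | 2-methylcyclohex-2-en-1-one | CC1=CCCCC1=O | starting material
2 | (S)-2-methylcyclohex-2-en-1-ol | O[C@H]1CCCC=C1C | intermediate
3 | (1S,2S,3R)-2,3-epoxy-2-methylcyclohexan-1-ol (epoxide cis to OH) | O1[C@]2(C)[C@H]1CCC[C@@H]2O | intermediate
4 | (2R,3R)-2,3-epoxy-2-methylcyclohexan-1-one | O1[C@]2(C)[C@H]1CCCC2=O | intermediate
5 | (2R,3S)-2,3-dihydroxy-2-methylcyclohexan-1-one | O[C@]1(C)[C@@H](O)CCCC1=O | intermediate
6 | (3aR,7aS)-2,2,3a-trimethylhexahydro-1,3-benzodioxol-4-one (trans-fused acetonide) | CC1(C)O[C@]2(C)[C@@H](O1)CCCC2=O | intermediate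
7 | (3aR,7aS)-2,2,3a,5-tetramethylhexahydro-1,3-benzodioxol-4-one (C5 epimers) | CC1(C)O[C@]2(C)[C@@H](O1)CCC(C)C2=O | intermediate
8 | (3aR,7aS)-2,2,3a,5-tetramethyl-3a,6,7,7a-tetrahydro-1,3-benzodioxol-4-yl trifluoromethanesulfonate | CC1(C)O[C@]2(C)[C@@H](O1)CCC(C)=C2OS(=O)(=O)C(F)(F)F | intermediate
9 | (3aS,7aS)-2,2,3a,5-tetramethyl-3a,6,7,7a-tetrahydro-1,3-benzodioxole-4-carbaldehyde (ring-A enal) | CC1(C)O[C@]2(C)[C@@H](O1)CCC(C)=C2C=O | intermediate
10 | methyl acetoacetate | CC(=O)CC(=O)OC | starting material
11 | methyl (E)-2-acetyl-3-[(3aS,7aS)-2,2,3a,5-tetramethyl-3a,6,7,7a-tetrahydro-1,3-benzodioxol-4-yl]prop-2-enoate (acetyl cis to the ring) | CC1(C)O[C@]2(C)[C@@H](O1)CCC(C)=C2/C=C(\C(C)=O)C(=O)OC | intermediate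
12 | 2H-pyran valence isomer of 11 (acetyl oxygen bonded to C10; C10 epimers) | CC1(C)O[C@]2(C)[C@@H](O1)CCC3(C)OC(C)=C(C(=O)OC)C=C23 | intermediate
13 | tert-butyldimethylsilyl enol ether of the methyl ketone of 11 (2-silyloxytriene) | CC1(C)O[C@]2(C)[C@@H](O1)CCC(C)=C2/C=C(\C(=C)O[Si](C)(C)C(C)(C)C)C(=O)OC | intermediate
14 | methyl (3S,4S,10R)-8-(tert-butyldimethylsilyloxy)-3,4-(isopropylidenedioxy)-12,13-dinoreudesma-5,7-dien-11-oate | CC1(C)O[C@]2(C)[C@@H](O1)CC[C@]3(C)CC(O[Si](C)(C)C(C)(C)C)=C(C(=O)OC)C=C23 | intermediate
15 | lithium alkoxide of the C11 dimethylcarbinol (C8 silyl dienol ether kept) | [Li+].CC1(C)O[C@]2(C)[C@@H](O1)CC[C@]3(C)CC(O[Si](C)(C)C(C)(C)C)=C(C(C)(C)[O-])C=C23 | intermediate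
16 | (3S,4S,10R)-8,11-bis(tert-butyldimethylsilyloxy)-3,4-(isopropylidenedioxy)eudesma-5,7-diene | CC1(C)O[C@]2(C)[C@@H](O1)CC[C@]3(C)CC(O[Si](C)(C)C(C)(C)C)=C(C(C)(C)O[Si](C)(C)C(C)(C)C)C=C23 | intermediate
17 | (3S,4S,5R,10R)-11-(tert-butyldimethylsilyloxy)-3,4-(isopropylidenedioxy)eudesm-6-en-8-one | CC1(C)O[C@]2(C)[C@@H](O1)CC[C@]3(C)CC(=O)C(C(C)(C)O[Si](C)(C)C(C)(C)C)=C[C@H]32 | intermediate
18 | (3S,4S,5R,10R)-11-(tert-butyldimethylsilyloxy)-3,4-dihydroxyeudesm-6-en-8-one | O[C@]1(C)[C@@H](O)CC[C@]2(C)CC(=O)C(C(C)(C)O[Si](C)(C)C(C)(C)C)=C[C@H]21 | intermediate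
19 | (E)-2-methylbut-2-en-1-ol | C/C=C(\C)CO | starting material
20 | [(2R,3R)-2,3-dimethyloxiran-2-yl]methanol | OC[C@@]1(C)O[C@@H]1C | intermediate
21 | (2S,3R)-2,3-dimethyloxirane-2-carboxylic acid | OC(=O)[C@@]1(C)O[C@@H]1C | intermediate
22 | (2R,3S)-3-chloro-2-hydroxy-2-methylbutanoic acid | OC(=O)[C@@](C)(O)[C@H](C)Cl | intermediate
23 | triethylsilyl (2R,3S)-3-chloro-2-methyl-2-(triethylsilyloxy)butanoate | CC[Si](CC)(CC)OC(=O)[C@@](C)(O[Si](CC)(CC)CC)[C@H](C)Cl | intermediate
24 | (2R,3S)-3-chloro-2-methyl-2-(triethylsilyloxy)butanoic acid | OC(=O)[C@@](C)(O[Si](CC)(CC)CC)[C@H](C)Cl | intermediate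
25 | mixed anhydride of 24 with 2,4,6-trichlorobenzoic acid | O=C(OC(=O)[C@@](C)(O[Si](CC)(CC)CC)[C@H](C)Cl)c1c(Cl)cc(Cl)cc1Cl | intermediate
26 | 18 acylated on O3 by 24 (O4 free; O11 as TBS ether; O2' as TES ether) | O[C@]1(C)[C@@H](OC(=O)[C@@](C)(O[Si](CC)(CC)CC)[C@H](C)Cl)CC[C@]2(C)CC(=O)C(C(C)(C)O[Si](C)(C)C(C)(C)C)=C[C@H]21 | intermediate
27 | 4-O-acetate of 26 | CC(=O)O[C@]1(C)[C@@H](OC(=O)[C@@](C)(O[Si](CC)(CC)CC)[C@H](C)Cl)CC[C@]2(C)CC(=O)C(C(C)(C)O[Si](C)(C)C(C)(C)C)=C[C@H]21 | intermediate
28 | (3S,4S,5R,10R)-4-acetoxy-3-[(2R,3S)-3-chloro-2-hydroxy-2-methylbutanoyloxy]-11-hydroxyeudesm-6-en-8-one | CC(=O)O[C@]1(C)[C@@H](OC(=O)[C@@](C)(O)[C@H](C)Cl)CC[C@]2(C)CC(=O)C(C(C)(C)O)=C[C@H]21 | target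

**Step count**
Total: 18 steps. Longest linear sequence: 14 steps (steps 1–12, 17 and 18); steps 13–16 make the acid fragment.

**Steps most likely to fail**

Step 9. The methyl ketone may be silylated too slowly, so that the material rests at the oxygen-closed valence isomer; the silyl triflate may open the strained trans-acetonide; and the facial selectivity of the electrocyclisation at C10 may be modest. The fallback separates the condensation from the carbon–carbon closure and closes an enolate instead of a silyl enol ether. It sets out from 9 and 10: the condensation alone (piperidine, AcOH, PhMe, 80 °C) should give the isolable 2H-pyran 12. MeLi/CeCl3 (THF, −78 °C) then converts its ester into the dimethylcarbinol while the ketone stays masked as the pyran enol ether, giving the pyran carbinol F1. TBSOTf/2,6-lutidine gives the pyran silyl ether F2. KOt-Bu (THF, 0 °C) opens the pyran to the cis-dienone and deprotonates its methyl ketone, and the trienolate undergoes the isophorone-type 6π closure. Protonation on work-up returns to the route at 17, so steps 10 and 11 are not needed.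

Step 18. Acetyl transfer to the tertiary O4, flanked by the bulky C3 ester, may be too slow, and forcing conditions invite acyl migration or elimination. The fallback puts the acetate on before the C3 ester through a cyclic orthoester. It sets out from 18: MeC(OMe)3 with PPTS gives the cyclic 3,4-orthoacetate F3. Brief treatment with aqueous AcOH should open it mainly to the ester of the more hindered oxygen, the 4-acetate with free O3 F4. Yamaguchi esterification of F4 with 24 (through 25) returns to the route at 27, and HF·pyridine then gives 28.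

Step 8. Hydride transfer from tin to the crowded vinylpalladium intermediate may outrun CO insertion, so that the triflate is lost by reduction. The fallback is carbonylative esterification followed by redox adjustment. It sets out from 8: Pd(OAc)2, PPh3, CO, MeOH, Et3N in DMF gives the methyl ester F5; i-Bu2AlH (CH2Cl2, −78 °C) gives the allylic alcohol F6; MnO2 (CH2Cl2) returns to the route at 9.

Further compounds
F1 | step 9 | pyran carbinol (2H-pyran 12 with C(CH3)2OH in place of CO2Me) | CC1(C)O[C@]2(C)[C@@H](O1)CCC3(C)OC(C)=C(C(C)(C)O)C=C23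
F2 | step 9 | pyran silyl ether (tert-butyldimethylsilyl ether of F1) | CC1(C)O[C@]2(C)[C@@H](O1)CCC3(C)OC(C)=C(C(C)(C)O[Si](C)(C)C(C)(C)C)C=C23
F3 | step 18 | cyclic 3,4-(1-methoxyethylidene) orthoacetate of 18 | COC1(C)O[C@]2(C)[C@@H](O1)CC[C@]3(C)CC(=O)C(C(C)(C)O[Si](C)(C)C(C)(C)C)=C[C@H]32
F4 | step 18 | (3S,4S,5R,10R)-4-acetoxy-11-(tert-butyldimethylsilyloxy)-3-hydroxyeudesm-6-en-8-one | CC(=O)O[C@]1(C)[C@@H](O)CC[C@]2(C)CC(=O)C(C(C)(C)O[Si](C)(C)C(C)(C)C)=C[C@H]21
F5 | step 8 | methyl (3aS,7aS)-2,2,3a,5-tetramethyl-3a,6,7,7a-tetrahydro-1,3-benzodioxole-4-carboxylate | CC1(C)O[C@]2(C)[C@@H](O1)CCC(C)=C2C(=O)OC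
F6 | step 8 | [(3aS,7aS)-2,2,3a,5-tetramethyl-3a,6,7,7a-tetrahydro-1,3-benzodioxol-4-yl]methanol | CC1(C)O[C@]2(C)[C@@H](O1)CCC(C)=C2CO
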